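Late in a run I want to know one thing: has the flask stopped, or is it just slow? I count half-lives to tell.

| setting | Wednesday's | birch | elm |
|---|---|---|---|
| starting material | 0.10 M | 0.10 M | 0.10 M |
| protic impurity | 0.010 M | 0.0100 M | 0.0100 M |
| catalyst | 3 mM | 2.0 mM | 2.0 mM |
| added ligand | 6.9 mM | 6.9 mM | 6.9 mM |
| temperature | 35 °C | 35 °C | 5 °C |
| remark | run made earlier |  |  |
| time |  | 30 h | 30 h |

Wednesday's run (percent of the starting material charged)

| time / h | target / % |
|---|---|
| 0.200 | 1.4 |
| 0.667 | 3.9 |
| 1.00 | 6.0 |
| 1.50 | 8.1 |
| 2.50 | 11.7 |
| 3.00 | 12.9 |

(scatter of a reading: 0.5 percentage points)

- the best flask by amount of target, in percent of the starting material charged; "all alike" if 1.5 percentage points covers them all (birch / elm / all alike)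
- amount of target at the end, in percent of the starting material charged, birch
- amount of target at the end, in percent of the starting material charged, elm

- the earlier runs do not show what temperature does; that part of a forecast is a guess
- no earlier run changes the charge of catalyst; that part of a forecast is a guess

Wednesday's readings bend. The target gains 8.1 % in the first 1.50 h and 4.8 percentage points in the next 1.50 h. If the gain fades as a pseudo-first-order process, the ratio of these two gains gives the stopping half-life, the time in which the gain still to come halves: 1.99 h. It is a reading and carries the scatter. The same two gains put the plateau near 19.9 %.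

My bench rule says a first-order process is over after 5 half-lives, with 3.12 % of it still to come. Birch runs 30 h at 35 °C. That is 15.1 half-lives if its clock is Wednesday's, more than the rule asks, so I take birch as stopped. I guess that the plateau follows the catalyst, and I commit to 13.3 % for birch.

Elm is where the rule may break. It stands at 5 °C, and the earlier runs show nothing about temperature. Dividing 15.1 by 5 gives 3.02. If the cooling slows the clock by more than that factor, elm is unfinished at 30 h and the plateau no longer answers. I expect just that, with elm below birch.

The forecast says birch. It gives birch 15 %, within 10 % to 35 %, a little above mine. It gives elm 9 %, within 4 % to 17 %, and calls the cooling “a guess of about 8–10 times slower”.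

The flasks give 12.9 % in birch and 3.24 % in elm, so birch is best.

    starting material + catalyst → catalyst + target (k = 0.960 M⁻¹ min⁻¹, Ea = 69.0 kJ mol⁻¹)
    starting material → side product (k = 0.00490 min⁻¹, Ea = 95.0 kJ mol⁻¹)
    starting material + protic impurity → quenched substrate (k = 0.150 M⁻¹ min⁻¹, Ea = 80.0 kJ mol⁻¹)
    catalyst + added ligand ⇌ idle complex, settled at all times (K = 240 M⁻¹, ΔH = −28.0 kJ mol⁻¹)
    (constants at 35 °C)

The forecast and the flask part on elm. Elm needs 88.3 h to half conversion, 44.4 times Wednesday's half-life, so its run is 0.340 of that time. Elm is low through the length of the run, against one ten times as long, acting together with the parking of catalyst and added ligand as idle complex, both ways. Without that parking elm gives 15.4 % against 3.24 %, and run to 300 h elm gives 14.6 %.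

Now take a flask like elm kept at 30 °C. Spreading that factor evenly over the degrees, and setting aside that Wednesday's held more catalyst, I reckon a half-life of 3.74 h. That makes 8.02 half-lives, past the rule, with 0.385 % of the starting material left. That flask holds 0.282 % of it and 13.6 % target at 30.0 h.

Readings and results come from a simulation from invented constants.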